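Wednesday's and Thursday's flasks each hold 1.1 mM of impurity, and the choice for the next run lies between 0.60 mM and 1.8 mM of free catalyst.

in all of them: left-handed substrate 0.20 M; right-handed substrate 0.20 M; impurity 1.1 mM
- winter: partner 0.30 M; free catalyst 0.35 mM; run made earlier
- dawn: partner 0.30 M; free catalyst 1.4 mM; run made earlier
- Thursday's: partner 0.300 M; free catalyst 1.8 mM; time 80 min
- Wednesday's: partner 0.300 M; free catalyst 0.60 mM; time 80 min

- winter (time / min: right-handed substrate / %, left-handed substrate / %, left-handed product / %): 5.00: 48, 51, 0; 10.0: 51, 52, 5; 25.0: 49, 51, 2; 60.0: 50, 50, 1
- dawn (time / min: right-handed substrate / %, left-handed substrate / %, left-handed product / %): 15.0: 45, 44, 5; 30.0: 45, 41, 9; 40.0: 43, 38, 10; 60.0: 45, 36, 17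

(scatter of a reading: 1.5 percentage points)

- free catalyst is single-handed; left-handed substrate and right-handed substrate are mirror images of each other, charged as a racemate, each of them at the stated concentration
- an excess is the difference of the two amounts in percent of their sum
- an excess is below zero if the other one leads

- which one finishes higher in excess of right-handed substrate over left-handed substrate among what is left of the two ("neither" within 2 percentage points) (Thursday's / Wednesday's / neither)
- excess of right-handed substrate over left-handed substrate among what is left of the two at the end, Thursday's
- excess of right-handed substrate over left-handed substrate among what is left of the two at the end, Wednesday's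

The winter run, charged with 0.35 mM of free catalyst, less than its 1.1 mM of impurity, leaves right-handed substrate at 50% and left-handed substrate at 50% after 60.0 min. The dawn run, charged with 1.4 mM, does react. This reckoning therefore takes the impurity as removing catalyst one to one and counts the margin m = c(free catalyst) − c(impurity), which at dawn is 0.300 mM. The joint loss of the substrates in the dawn run reads 19 percentage points at 40.0 min and 19 points at 60.0 min, but with a scatter of 1.5 points on each reading these two sums show no stop, and left-handed product reads 10% and then 17% at those times. Substrate converted by 60.0 min divided by m gives 253, the turnover number per mole of catalyst above the impurity; it is a reading at that time, not a final count, and carries the scatter.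

Wednesday's charge is less than the impurity, so this reckoning expects no turnovers there and an excess near zero. Thursday's m is 0.700 mM, and the same count, read at 60.0 min in the dawn run and carried unchanged to a flask of 80 min, converts 44.3% of the substrates charged. That is 0.177 M, less than the 0.300 M of partner. Left-handed substrate made up 65.1% of the loss pooled over the dawn readings, which puts Thursday's excess at 24.0%. The decision is to charge Thursday's recipe.

The forecast also names Thursday's, with 40% for Thursday's and 0% for Wednesday's. It stands above this reckoning on Thursday's flask, reading that “Right-handed substrate drops about 5 points early, then stays flat”.

Thursday's finishes higher, at 16.7% against 0.233% for Wednesday's.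

    partner + free catalyst + left-handed substrate → free catalyst + left-handed product (k = 100 L² mol⁻² min⁻¹)
    partner + free catalyst + right-handed substrate → free catalyst + right-handed product (k = 50.0 L² mol⁻² min⁻¹)
    free catalyst + impurity → spent catalyst A (k = 2500 L mol⁻¹ min⁻¹)
    free catalyst → spent catalyst B (k = 0.0150 min⁻¹)

Thursday's flask ends with 24.5% of left-handed product and 14.3% of right-handed product, which is 222 turnovers on its m. The neighbour flask is Wednesday's recipe with 2.40 mM of free catalyst, so its m is 1.30 mM. The dawn count then gives 0.329 M of substrate, more than the 0.300 M of partner, so the reckoning stops at 75.0% converted. That flask holds 31.6% of left-handed product and 19.7% of right-handed product after 80.0 min, which is 158 turnovers, with 32% of its partner remaining and an excess of 24.5%.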